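Product is made from third reagent and intermediate B, one of each at a turn, so the third reagent spent equals the product made. That reagent is charged at 95.0% of the starting material, less than partner or second reagent. This makes it the limiting reagent, and its charge is the product ceiling. The share of third reagent left, counted on its own charge, is then one minus product over ceiling.

| flask | starting material | partner | second reagent | third reagent | protic impurity | temperature | remark | time |
|---|---|---|---|---|---|---|---|---|
| violet | 20 mM | 2.5 equiv | 1.3 equiv | 0.95 equiv | 0.27 mM | 105 °C | run made earlier |  |
| teal | 20 mM | 2.5 equiv | 1.3 equiv | 0.95 equiv | 0.60 mM | 140 °C | run made earlier |  |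
| green | 20 mM | 2.5 equiv | 2.6 equiv | 0.95 equiv | 0.40 mM | 105 °C | run made earlier |  |
| Monday's | 20 mM | 2.50 equiv | 1.30 equiv | 0.950 equiv | 0.400 mM |  | at 110 °C until 8.0 min, from then on at 170 °C | 25 min |
| Friday's | 20 mM | 2.50 equiv | 1.30 equiv | 0.950 equiv | 0.400 mM |  | at 170 °C throughout | 25 min |

- violet (time / min: product / %, starting material / %): 1.33: 0, 70.7; 2.00: 1.0, 61.9; 3.00: 2.4, 52.2; 4.00: 3.3, 42.4; 6.00: 5.8, 35.7; 10.0: 11.5, 22.6; 15.0: 20.5, 12.7
- teal (time / min: product / %, starting material / %): 0.417: 0, 60.6; 0.833: 5.2, 42.9; 1.33: 12.1, 31.3; 2.00: 19.6, 21.6; 2.50: 24.7, 14.5; 3.00: 28.6, 11.1
- green (time / min: product / %, starting material / %): 1.33: 0, 72.3; 4.00: 3.4, 46.0; 8.00: 12.0, 25.5; 10.0: 15.5, 19.9; 15.0: 19.7, 12.4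

(readings scatter by 1 percentage point)

* the winner by amount of product, in percent of the starting material charged; "neither" if no more than 2 percentage points parts them (Monday's / Friday's / neither)
* how much product is there at the end, in percent of the starting material charged: Monday's
* how much product is there at the end, in percent of the starting material charged: Friday's

- in percentages every species weighs as the starting material in it: one homo dimer counts as two
- reactions considered so far: second reagent + intermediate A -> intermediate B; starting material + partner -> intermediate A; 2 starting material -> homo dimer; third reagent + intermediate B -> product; starting material + protic impurity -> quenched substrate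

Which numbers must we know well? A [protic impurity] of 0.400 mM against a [starting material] of 20 mM is worth 2.00% of the charge, one for one, and the 98.0% it leaves stays above the ceiling. The second reagent looks less pressing: the green run, with twice the second reagent of the violet run and also more protic impurity, leads it in product by 4 percentage points at 10.0 min but trails by 0.8 points at 15.0 min, under the scatter of 1 point. Time looks harmless as well, since the teal run had 11.1% starting material left after 3.00 min at 140 °C, and Friday's runs 25 min at 170 °C.

What must be known is how far below the ceiling the product stops, which is the split of starting material between partner and homo dimer. At similar starting material left, 11.1% and 12.7%, the hotter teal run, which also holds more protic impurity, shows 28.6% product against 20.5% in the violet run. We therefore commit to Friday's ahead of Monday's, which spends its first 8.0 min at 110 °C.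

The forecast says Friday's, with 49% for Monday's and 59% for Friday's, reasoning that “heat favours product over dimer”. By the ceiling, its Friday's figure means 37.9% of the third reagent left.

The flask gives 46.2% for Monday's and 55.1% for Friday's, so Friday's wins.

    second reagent + intermediate A → intermediate B (k = 0.510 M⁻¹ s⁻¹, Ea = 67.0 kJ mol⁻¹)
    starting material + partner → intermediate A (k = 0.0300 M⁻¹ s⁻¹, Ea = 67.0 kJ mol⁻¹)
    2 starting material → homo dimer (k = 0.110 M⁻¹ s⁻¹, Ea = 55.0 kJ mol⁻¹)
    third reagent + intermediate B → product (k = 0.190 M⁻¹ s⁻¹, Ea = 77.0 kJ mol⁻¹)
    starting material + protic impurity → quenched substrate (k = 10.0 M⁻¹ s⁻¹, Ea = 66.0 kJ mol⁻¹)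
    (constants at 110 °C)

The ceiling turns Friday's product into 42.0% of third reagent left, which is what that flask holds (42.0%). Friday's stops short of the ceiling because of the loss to homo dimer: with that step struck out, the same flask makes 95.0%. The neighbour of Monday's with 4.20 equiv of partner makes 56.7%, for which the ceiling gives 40.3% of third reagent left, and that neighbour holds 40%.

(Readings and results were generated by integration on assumed constants; scatter was added.)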